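In a one-step world the next reading stands above the last until substrate or partner is used up, so you simply wait. The earlier runs did not behave that way.

| flask | left-handed substrate | right-handed substrate | partner | free catalyst | racemization catalyst | remark | time |
|---|---|---|---|---|---|---|---|
| blue | 1 mM | 1 mM | 2 equiv | 0.5 mol% | 2 mol% | run made earlier |  |
| amber | 1 mM | 1 mM | 4.5 equiv | 0.5 mol% | 2 mol% | run made earlier |  |
| green | 2 mM | 2 mM | 3 equiv | 0.5 mol% | 2 mol% | run made earlier |  |
| flask | 1.0 mM | 1.0 mM | 3.00 equiv | 0.5 mol% | 2 mol% |  | 3.0 min |

| run | time / min | left-handed product / % | right-handed product / % |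
|---|---|---|---|
| blue | 0.500 | 35 | 21 |
| blue | 1.00 | 36 | 23 |
| blue | 1.33 | 37 | 23 |
| blue | 2.00 | 37 | 21 |
| blue | 2.50 | 37 | 23 |
| amber | 0.200 | 38 | 23 |
| amber | 0.667 | 38 | 27 |
| amber | 1.00 | 38 | 25 |
| amber | 1.50 | 41 | 23 |
| amber | 2.50 | 40 | 27 |
| green | 0.200 | 48 | 34 |
| green | 0.333 | 50 | 34 |
| green | 0.667 | 49 | 35 |
| green | 1.33 | 53 | 36 |
| green | 2.50 | 50 | 36 |

(each reading ± 1.5 percentage points)

- free catalyst is single-handed; left-handed substrate and right-handed substrate are mirror images of each other, charged as a racemate, each of them at the stated concentration

- how much left-handed product there is at 3.0 min, in percent of the left-handed substrate and right-handed substrate together charged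
- how much right-handed product there is at 3.0 min, in percent of the left-handed substrate and right-handed substrate together charged

Turn the settings one at a time, counting both products together over each run's last 3 readings. By hand, more time brings more product, yet the blue run already reads 56.0% at 0.500 min and averages 59.3% late on. A stop set by partner should follow its charge, yet going from 2 equiv to 4.5 equiv lifts the plateau just to 64.7%. The green run has the same mol% of catalyst but twice the concentration, and 3 equiv of partner besides, so two settings differ, and it reaches 86.3%.

Suppose each catalyst lost takes a fixed fraction of the substrate still there. Then, once the catalyst is lost, ln(1/fraction of substrate left), divided by the catalyst charged in mM, is a constant: call it the reach. The readings give 180 mM⁻¹ for blue, 208 mM⁻¹ for amber and 199 mM⁻¹ for green.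

My reckoning takes green's reach, since its partner matches your flask. By this reckoning your flask keeps 37.0% of its substrate. With a left-handed share of 61.8% from blue and amber, that gives 39.0% left-handed and 24.1% right-handed product.

The forecast says 38% (36% to 40%) and 24% (22% to 26%), holding that “3.0 min should simply read the plateau”. My left-handed figure stands above its own.

Your flask gives 40.5% and 24.5%, so the forecast is right within the tolerance, though the left-handed figure stands just above its high end, and the reach's 63.0% stands against 65.0% together.

    partner + free catalyst + left-handed substrate → free catalyst + left-handed product (k = 2.00 × 10⁷ M⁻² s⁻¹)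
    partner + free catalyst + right-handed substrate → free catalyst + right-handed product (k = 1.00 × 10⁷ M⁻² s⁻¹)
    left-handed substrate + racemization catalyst ⇌ right-handed substrate + racemization catalyst, rate k3*[racemization catalyst]*[left-handed substrate] forward; the back reaction follows from the equilibrium constant (k = 2100 M⁻¹ s⁻¹)
    2 partner → self-condensation product (k = 2.00 M⁻¹ s⁻¹)
    partner + free catalyst → spent catalyst (k = 68.0 M⁻¹ s⁻¹)
    partner → decomposed reagent (k = 0.0230 s⁻¹)

With both substrates at their charge, a free catalyst turns over 441 times for each loss to spent catalyst. Spent catalyst stands at 97.9% of the catalyst charged by 1.50 min, with 35% of each substrate still there at 3.00 min. Watch the catalyst weighing: the right-handed figure has moved by 5 points at 0.36 mol% of free catalyst, and a neighbouring flask with 0.12 mol%, all else as in yours, holds 15.1% and 7.96%, below the forecast's ranges. For that neighbouring flask the reach gives 21.2%, and it holds 23.1% together.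

(The earlier runs and the new flask were computed with made-up constants, noise included.)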